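The cyclohexane ring is cut into a four-carbon diene, whose termini are the CHBr carbon and the methyl-bearing C-O carbon, and a two-carbon dienophile, the gem-dimethyl carbon plus the ring-fusion CH, which is the alkene of 3-methylbut-2-enal. One catalytic enantioselective endo Diels-Alder reaction of a (2Z,4E)-5-bromo-2-silyloxypenta-2,4-diene forms the CHBr-CMe2 and C(Me)(O)-CH bonds and sets all three carbocyclic stereocentres through diene geometry, endo rule and catalyst. After one-carbon homologation to a lactol, the oxepene ring is annulated by an oxa-Michael/Horner-Wadsworth-Emmons sequence; bromide exchange and ester reduction finish.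

Key step: step 4

Remark on the chemistry: alcohol 1 is used as the racemate because its stereocentre is destroyed in step 2; enol ether 8 (E/Z), lactol 9 (anomers) and phosphonate 12 (E/Z) are used as mixtures because these stereo-elements disappear later.
Remark on the chemistry: the sense of induction in step 4 is assigned by analogy with the oxazaborolidinium model for enals; the catalyst is the only source of chirality, so its enantiomer would correct an opposite sense.

Step 1
Reactants: 1 pent-4-yn-2-ol
Product: 2 (E)-5-bromopent-4-en-2-ol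
Conditions: Cp2Zr(H)Cl (2.2 equiv), THF, 0 °C to rt; then NBS, 0 °C
Reagents that add atoms: N-bromosuccinimide, O=C1CCC(=O)N1Br
Why: Syn-hydrozirconation of the terminal alkyne (Schwartz reagent; the first equivalent is consumed by the hydroxyl group) puts the metal on the terminal carbon, and bromodezirconation with retention should give the (E)-vinyl bromide.

Step 2
Reactants: 2 (E)-5-bromopent-4-en-2-ol
Product: 3 (E)-5-bromopent-4-en-2-one
Conditions: Dess-Martin periodinane, CH2Cl2, 0 °C to rt; crude product used directly
Reagents that add atoms: none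
Why: Dess-Martin oxidation of the secondary alcohol under neutral, non-enolising conditions should give the beta,gamma-unsaturated ketone without migration of the double bond into conjugation.

Step 3
Reactants: 3 (E)-5-bromopent-4-en-2-one
Product: 4 tert-butyl{[(2Z,4E)-5-bromopenta-2,4-dien-2-yl]oxy}dimethylsilane
Conditions: TBSOTf, Et3N, CH2Cl2, -78 to 0 °C
Reagents that add atoms: tert-butyldimethylsilyl trifluoromethanesulfonate, CC(C)(C)[Si](C)(C)OS(=O)(=O)C(F)(F)F
Why: Soft enolisation (silyl triflate/amine) removes the doubly activated C-3 proton between the carbonyl and the vinyl bromide to give the conjugated 2-silyloxy diene, and the (2Z) geometry (oxygen cis to the vinyl group, methyl trans) is the one favoured for enol silanes of methyl ketones because it avoids the cis methyl/vinyl interaction.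

Step 4
Reactants: 4 tert-butyl{[(2Z,4E)-5-bromopenta-2,4-dien-2-yl]oxy}dimethylsilane; 5 3-methylbut-2-enal
Product: 6 (1S,2S,5S)-5-bromo-2-[(tert-butyldimethylsilyl)oxy]-2,6,6-trimethylcyclohex-3-ene-1-carbaldehyde (Br, CHO and ring CH3 all cis)
Conditions: (S)-3,3-diphenyl-1-(2-methylphenyl)tetrahydropyrrolo[1,2-c][1,3,2]oxazaborole·Tf2NH (20 mol %), CH2Cl2, 4 Å MS, -40 to -20 °C
Reagents that add atoms: none
Why: The protonated oxazaborolidine binds the formyl group of 5 and lowers its LUMO, so that diene 4 adds across the C=C bond of the enal in a concerted but asynchronous [4+2] cycloaddition whose leading bond joins the bromine-bearing diene terminus to the beta-carbon, the future CMe2. The closest known reaction types are the Lewis acid-catalysed Diels-Alder reactions of 3-methylbut-2-enal or mesityl oxide with 1-substituted dienes and the oxazaborolidinium-catalysed cycloadditions of enals with silyloxy dienes. The cyclohexene ring is closed by an intermolecular [4+2] cycloaddition in which both new ring bonds form suprafacially on each partner, and no second ring is formed at this stage. The Br-bearing centre follows from the (4E) vinyl bromide and the quaternary C-O centre from the (2Z) enol ether (Br and CH3 both outside, hence cis), the formyl-bearing centre from the endo orientation of the CHO group (cis to Br and CH3), and the absolute configuration from the catalyst, which shields one face of the bound s-trans enal. The step needs ortho regioselectivity, secured by the silyloxy donor that makes the brominated terminus the nucleophilic end of the diene. It also needs C=C over C=O periselectivity and suppression of Mukaiyama-type addition, for which the organised catalyst-aldehyde complex and the bulky silyl group are relied on.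

Step 5
Reactants: 6 (1S,2S,5S)-5-bromo-2-[(tert-butyldimethylsilyl)oxy]-2,6,6-trimethylcyclohex-3-ene-1-carbaldehyde
Product: 7 (1S,3S,6S)-3-bromo-6-[(tert-butyldimethylsilyl)oxy]-2,2,6-trimethylcyclohexane-1-carbaldehyde
Conditions: KO2CN=NCO2K (excess), AcOH, MeOH, 0 °C to rt
Reagents that add atoms: none
Why: Diimide reduction transfers H2 concertedly and syn to the cis-disubstituted ring alkene and should leave the aldehyde, the silyl ether and the allylic C-Br bond (which catalytic hydrogenation would cleave) untouched; no stereocentre is created.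

Step 6
Reactants: 7 (1S,3S,6S)-3-bromo-6-[(tert-butyldimethylsilyl)oxy]-2,2,6-trimethylcyclohexane-1-carbaldehyde
Product: 9 (3aS,5S,7aS)-5-bromo-4,4,7a-trimethyloctahydro-1-benzofuran-2-ol (lactol; anomeric mixture), via methyl enol ether 8 (not isolated)
Conditions: Ph3P(CH2OMe)Cl, KN(SiMe3)2, THF, 0 °C to rt; then 48% aqueous HF, MeCN, rt
Reagents that add atoms: (methoxymethyl)triphenylphosphonium chloride, COC[P+](c1ccccc1)(c1ccccc1)c1ccccc1.[Cl-]; water, O
Why: Wittig methoxymethylenation followed by aqueous acid gives the one-carbon homologated aldehyde (the former formyl carbon becomes the CH2 next to the ring fusion), HF also cleaves the tertiary silyl ether, and the gamma-hydroxy aldehyde should close to the trans-fused lactol; the alpha-stereocentre is the thermodynamically preferred equatorial one, so any epimerisation converges on it.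

Step 7
Reactants: 10 (tert-butyldimethylsilyloxy)acetaldehyde; 11 trimethyl phosphonoacetate
Product: 12 methyl 4-[(tert-butyldimethylsilyl)oxy]-2-(dimethoxyphosphoryl)but-2-enoate (E/Z mixture)
Conditions: TiCl4, N-methylmorpholine, THF, 0 °C to rt
Reagents that add atoms: none
Why: Lehnert-type Knoevenagel condensation of the aldehyde with the phosphonoacetate should give the alkylidene phosphonoacetate, a doubly activated Michael acceptor whose alkene geometry is irrelevant.

Step 8
Reactants: 9 (3aS,5S,7aS)-5-bromo-4,4,7a-trimethyloctahydro-1-benzofuran-2-ol; 12 methyl 4-[(tert-butyldimethylsilyl)oxy]-2-(dimethoxyphosphoryl)but-2-enoate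
Product: 14 methyl (2R,5aS,7S,9aS)-7-bromo-2-{[(tert-butyldimethylsilyl)oxy]methyl}-6,6,9a-trimethyl-2,5,5a,6,7,8,9,9a-octahydro-1-benzoxepine-3-carboxylate, via phosphonate Michael adduct 13 (not isolated)
Conditions: NaH, THF, 0 to 40 °C
Reagents that add atoms: none
Why: Tandem oxa-Michael/intramolecular Horner-Wadsworth-Emmons annulation: the sodium alkoxide of lactol 9 is in ring-chain equilibrium with the tertiary alkoxide/aldehyde, which adds reversibly to 12 to give phosphonate carbanion 13, and irreversible olefination of the tethered aldehyde closes the seven-membered ring with its cis alkene; because the conjugate addition is reversible, the new C-O stereocentre is fixed only in the ring closure, which is expected to run through the adduct whose CH2OSi arm sits pseudo-axial at C-2, clear of the phosphoryl and ester groups on the neighbouring carbon (avoidance of allylic 1,2-strain in the developing alkene), and on the trans-fused ring this arm points to the face of the angular methyl group, which is the (2R) epimer.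

Step 9
Reactants: 14 methyl (2R,5aS,7S,9aS)-7-bromo-2-{[(tert-butyldimethylsilyl)oxy]methyl}-6,6,9a-trimethyl-2,5,5a,6,7,8,9,9a-octahydro-1-benzoxepine-3-carboxylate
Product: 15 methyl (2R,5aS,7S,9aS)-7-bromo-2-(bromomethyl)-6,6,9a-trimethyl-2,5,5a,6,7,8,9,9a-octahydro-1-benzoxepine-3-carboxylate
Conditions: Ph3PBr2, CH2Cl2, 0 °C to rt
Reagents that add atoms: triphenylphosphine dibromide, BrP(Br)(c1ccccc1)(c1ccccc1)c1ccccc1
Why: Triphenylphosphine dibromide converts a primary silyl ether directly into the bromide (silyl transfer to bromide, then SN2 displacement of the alkoxyphosphonium ion) and should leave the conjugated ester, the ring ether and the neopentyl-type secondary bromide untouched.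

Step 10
Reactants: 15 methyl (2R,5aS,7S,9aS)-7-bromo-2-(bromomethyl)-6,6,9a-trimethyl-2,5,5a,6,7,8,9,9a-octahydro-1-benzoxepine-3-carboxylate
Product: 16 [(2R,5aS,7S,9aS)-7-bromo-2-(bromomethyl)-6,6,9a-trimethyl-2,5,5a,6,7,8,9,9a-octahydro-1-benzoxepin-3-yl]methanol (target)
Conditions: i-Bu2AlH, CH2Cl2, -78 °C; aqueous potassium sodium tartrate
Reagents that add atoms: none
Why: i-Bu2AlH reduction takes the alpha,beta-unsaturated ester 1,2-selectively to the allylic alcohol at low temperature, where neither alkyl bromide is reduced; no stereocentre is affected.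

Compound list

1 | pent-4-yn-2-ol (racemic) | CC(O)CC#C | starting material
2 | (E)-5-bromopent-4-en-2-ol | CC(O)C/C=C/Br | intermediate
3 | (E)-5-bromopent-4-en-2-one | CC(=O)C/C=C/Br | intermediate
4 | tert-butyl{[(2Z,4E)-5-bromopenta-2,4-dien-2-yl]oxy}dimethylsilane | C/C(O[Si](C)(C)C(C)(C)C)=C/C=C/Br | intermediate
5 | 3-methylbut-2-enal | CC(C)=CC=O | starting material
6 | (1S,2S,5S)-5-bromo-2-[(tert-butyldimethylsilyl)oxy]-2,6,6-trimethylcyclohex-3-ene-1-carbaldehyde | CC1(C)[C@@H](Br)C=C[C@](C)(O[Si](C)(C)C(C)(C)C)[C@H]1C=O | intermediate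
7 | (1S,3S,6S)-3-bromo-6-[(tert-butyldimethylsilyl)oxy]-2,2,6-trimethylcyclohexane-1-carbaldehyde | CC1(C)[C@@H](Br)CC[C@](C)(O[Si](C)(C)C(C)(C)C)[C@H]1C=O | intermediate
8 | tert-butyl{[(1S,2S,4S)-4-bromo-2-(2-methoxyethenyl)-1,3,3-trimethylcyclohexyl]oxy}dimethylsilane (E/Z mixture) | CC1(C)[C@@H](Br)CC[C@](C)(O[Si](C)(C)C(C)(C)C)[C@H]1C=COC | intermediate (not isolated)
9 | (3aS,5S,7aS)-5-bromo-4,4,7a-trimethyloctahydro-1-benzofuran-2-ol (anomeric mixture) | CC1(C)[C@@H](Br)CC[C@]2(C)OC(O)C[C@@H]12 | intermediate
10 | (tert-butyldimethylsilyloxy)acetaldehyde | CC(C)(C)[Si](C)(C)OCC=O | starting material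
11 | trimethyl phosphonoacetate | COC(=O)CP(=O)(OC)OC | starting material
12 | methyl 4-[(tert-butyldimethylsilyl)oxy]-2-(dimethoxyphosphoryl)but-2-enoate (E/Z mixture) | COC(=O)C(=CCO[Si](C)(C)C(C)(C)C)P(=O)(OC)OC | intermediate
13 | methyl (3S)-3-{[(1S,2S,4S)-4-bromo-1,3,3-trimethyl-2-(2-oxoethyl)cyclohexyl]oxy}-4-[(tert-butyldimethylsilyl)oxy]-2-(dimethoxyphosphoryl)butanoate (formed as its carbanion; C-2 unassigned) | CC1(C)[C@@H](Br)CC[C@](C)(O[C@@H](CO[Si](C)(C)C(C)(C)C)C(C(=O)OC)P(=O)(OC)OC)[C@H]1CC=O | intermediate (not isolated)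
14 | methyl (2R,5aS,7S,9aS)-7-bromo-2-{[(tert-butyldimethylsilyl)oxy]methyl}-6,6,9a-trimethyl-2,5,5a,6,7,8,9,9a-octahydro-1-benzoxepine-3-carboxylate | CC1(C)[C@@H](Br)CC[C@]2(C)O[C@@H](CO[Si](C)(C)C(C)(C)C)C(C(=O)OC)=CC[C@@H]12 | intermediate
15 | methyl (2R,5aS,7S,9aS)-7-bromo-2-(bromomethyl)-6,6,9a-trimethyl-2,5,5a,6,7,8,9,9a-octahydro-1-benzoxepine-3-carboxylate | CC1(C)[C@@H](Br)CC[C@]2(C)O[C@@H](CBr)C(C(=O)OC)=CC[C@@H]12 | intermediate
16 | [(2R,5aS,7S,9aS)-7-bromo-2-(bromomethyl)-6,6,9a-trimethyl-2,5,5a,6,7,8,9,9a-octahydro-1-benzoxepin-3-yl]methanol | CC1(C)[C@@H](Br)CC[C@]2(C)O[C@@H](CBr)C(CO)=CC[C@@H]12 | target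

Total step count: 10
Longest linear sequence: 9 (steps 1 to 6 and 8 to 10; step 7 prepares the second fragment)

Steps most likely to fail

1. Step 4 (key step). The beta,beta-disubstituted enal and the fully substituted silyloxy terminus are both sluggish. The acid catalyst may instead trigger addition at the formyl group (hetero-Diels-Alder or vinylogous Mukaiyama aldol) or silyl transfer, and facial discrimination may be poor. Fallback: it sets out from compounds 4 and 5 and comes back to the route at compound 6. Diene 4 and enal 5 are combined without any acid at about 13 kbar (CH2Cl2, 25 °C), conditions under which silyloxy dienes add to hindered enals by the carbon-carbon pathway, to give the racemic endo adduct F1. Condensation of this aldehyde with (1R,2R)-N,N'-dimethyl-1,2-diphenylethane-1,2-diamine gives two diastereomeric imidazolidines that are separated by chromatography. The one derived from the (1S,2S,5S)-aldehyde is the imidazolidine F2, which is hydrolysed with dilute aqueous HCl in ether to return aldehyde 6, with recovery of the diamine.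

2. Step 8. The hindered tertiary alkoxide may add too slowly to the beta-substituted acceptor, so that aldol self-condensation, transannular displacement of the secondary bromide or deconjugation of the acceptor take over. In addition, the axial methyl group across the ether oxygen may override the expected preference in the ring closure and deliver the wrong C-O epimer. Fallback: it sets out from lactol 9 and comes back to the route at target 16. Lactol 9 is methylenated (Ph3P=CH2, THF) to the homoallylic tertiary alcohol F3, (1S,2S,4S)-4-bromo-1,3,3-trimethyl-2-(prop-2-en-1-yl)cyclohexan-1-ol. Its lithium alkoxide (n-BuLi, THF, -78 °C) is acylated with 2-{[(tert-butyldimethylsilyl)oxy]methyl}acryloyl chloride to the acrylate ester F4. Ring-closing metathesis with the second-generation Grubbs catalyst (toluene, 80 °C) gives the alpha,beta-unsaturated seven-membered lactone F5. Methylenation of the lactone carbonyl with Cp2TiMe2 (toluene, 70 °C) gives the exocyclic enol ether F6. Hydroboration with 9-BBN from the face anti to the angular methyl group, then NaOH/H2O2, gives the primary alcohol F7 with the required (2R) centre. Appel bromination (CBr4, PPh3) gives the bromide silyl ether F8, and HF-pyridine in THF removes the silyl group to arrive at 16.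

3. Step 6. The strongly basic ylide may enolise the hindered beta-silyloxy aldehyde or expel silanolate instead of adding to the neopentyl-type formyl group. Fallback: it sets out from aldehyde 7 and comes back to the route at lactol 9. Aldehyde 7 is converted with dimethyl (1-diazo-2-oxopropyl)phosphonate (K2CO3, MeOH) into the terminal alkyne F9. Anti-Markovnikov hydroboration with dicyclohexylborane and oxidation with NaBO3 give the homologated aldehyde F10. Aqueous HF in MeCN then removes the silyl group, and the hydroxy aldehyde closes to lactol 9.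

Further compounds

F1 | step 4 | racemic endo adduct, rac-(1S,2S,5S)-5-bromo-2-[(tert-butyldimethylsilyl)oxy]-2,6,6-trimethylcyclohex-3-ene-1-carbaldehyde (relative configuration as in 6; one enantiomer drawn) | CC1(C)[C@@H](Br)C=C[C@](C)(O[Si](C)(C)C(C)(C)C)[C@H]1C=O
F2 | step 4 | imidazolidine (aminal) of aldehyde 6 with (1R,2R)-N,N'-dimethyl-1,2-diphenylethane-1,2-diamine | CC1(C)[C@@H](Br)C=C[C@](C)(O[Si](C)(C)C(C)(C)C)[C@H]1C1N(C)[C@H](c2ccccc2)[C@@H](c2ccccc2)N1C
F3 | step 8 | (1S,2S,4S)-4-bromo-1,3,3-trimethyl-2-(prop-2-en-1-yl)cyclohexan-1-ol | CC1(C)[C@@H](Br)CC[C@](C)(O)[C@H]1CC=C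
F4 | step 8 | (1S,2S,4S)-4-bromo-1,3,3-trimethyl-2-(prop-2-en-1-yl)cyclohexyl 2-{[(tert-butyldimethylsilyl)oxy]methyl}prop-2-enoate | CC1(C)[C@@H](Br)CC[C@](C)(OC(=O)C(=C)CO[Si](C)(C)C(C)(C)C)[C@H]1CC=C
F5 | step 8 | (5aS,7S,9aS)-7-bromo-3-{[(tert-butyldimethylsilyl)oxy]methyl}-6,6,9a-trimethyl-5a,6,7,8,9,9a-hexahydro-1-benzoxepin-2(5H)-one | CC1(C)[C@@H](Br)CC[C@]2(C)OC(=O)C(CO[Si](C)(C)C(C)(C)C)=CC[C@@H]12
F6 | step 8 | tert-butyl{[(5aS,7S,9aS)-7-bromo-6,6,9a-trimethyl-2-methylidene-2,5,5a,6,7,8,9,9a-octahydro-1-benzoxepin-3-yl]methoxy}dimethylsilane | CC1(C)[C@@H](Br)CC[C@]2(C)OC(=C)C(CO[Si](C)(C)C(C)(C)C)=CC[C@@H]12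
F7 | step 8 | [(2R,5aS,7S,9aS)-7-bromo-3-{[(tert-butyldimethylsilyl)oxy]methyl}-6,6,9a-trimethyl-2,5,5a,6,7,8,9,9a-octahydro-1-benzoxepin-2-yl]methanol | CC1(C)[C@@H](Br)CC[C@]2(C)O[C@@H](CO)C(CO[Si](C)(C)C(C)(C)C)=CC[C@@H]12
F8 | step 8 | tert-butyl{[(2R,5aS,7S,9aS)-7-bromo-2-(bromomethyl)-6,6,9a-trimethyl-2,5,5a,6,7,8,9,9a-octahydro-1-benzoxepin-3-yl]methoxy}dimethylsilane | CC1(C)[C@@H](Br)CC[C@]2(C)O[C@@H](CBr)C(CO[Si](C)(C)C(C)(C)C)=CC[C@@H]12
F9 | step 6 | tert-butyl{[(1S,2S,4S)-4-bromo-2-ethynyl-1,3,3-trimethylcyclohexyl]oxy}dimethylsilane | CC1(C)[C@@H](Br)CC[C@](C)(O[Si](C)(C)C(C)(C)C)[C@H]1C#C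
F10 | step 6 | 2-[(1S,3S,6S)-3-bromo-6-[(tert-butyldimethylsilyl)oxy]-2,2,6-trimethylcyclohexyl]acetaldehyde | CC1(C)[C@@H](Br)CC[C@](C)(O[Si](C)(C)C(C)(C)C)[C@H]1CC=O
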